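**Plan**
1. Retrosynthesis: the prenyl alkene is cut back to an allyl group (cross-metathesis) and the three phenols to benzyl ethers. Ring C is then cut at O1–C2 and C4–C4a, giving a dibenzylated phloroglucinol (ring A) and a C2–C3–C4 unit that carries ring B. Last, C2 is cut from C3.
2. Enabling feature: O1 and C4a form a 1,3-O,C-dinucleophile of the symmetric phloroglucinol ring A (C4a is ortho/para to three oxygens; both carbons ortho to O1 are equivalent). C2 and C4 form a 1,3-dielectrophile at the β-hydroxy-acid level around C3. Joining C2 and C4 through one oxygen gives an α-aryl β-lactone, a strained four-membered ring that is absent from the target and is destroyed in the annulation.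
3. Forward order: ring B is dressed first (methyl, benzyl, allyl), the aldehyde is homologated to the arylacetic acid, C2 is added, and the lactone is closed. Ring C then forms in one flask: the phenoxide opens the lactone at C2 (O1–C2) and the freed carboxyl acylates C4a (C4–C4a).
4. Stereochemistry: C3 (S) is set once, by hydroxymethylation of a titanium enolate under control of a phenylalaninol-derived oxazolidinone auxiliary. No later step makes or breaks a bond at C3, and no base is used once the C4 ketone exists.
5. Endgame: debenzylation with BCl3/pentamethylbenzene, then cross-metathesis with 2-methyl-2-butene, so the acid-sensitive prenyl group is made last.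

Key step: step 10

Remark: isoflavanone numbering is used (ring C: O1, C2, C3, C4; ring A: C4a to C8a; ring B primed), and prenyl is read as 3-methylbut-2-en-1-yl.

Step 1
Reactants: 1 3-bromo-4,5-dihydroxybenzaldehyde
Product: 2 3-bromo-5-hydroxy-4-methoxybenzaldehyde
Conditions: MeI (1.05 equiv), Li2CO3 (1.1 equiv), DMF, 40 °C
Reagents that add atoms: iodomethane, CI
Why: Williamson etherification in which the 4-OH, para to the formyl group and ortho to bromine, is the more acidic phenol and should be methylated selectively when only about one equivalent of MeI and a weak base are offered.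

Step 2
Reactants: 2 3-bromo-5-hydroxy-4-methoxybenzaldehyde
Product: 3 3-(benzyloxy)-5-bromo-4-methoxybenzaldehyde
Conditions: BnBr, K2CO3, DMF, rt
Reagents that add atoms: benzyl bromide, BrCc1ccccc1
Why: Williamson etherification of the remaining phenol masks the future 3'-OH as a benzyl ether that should tolerate every step up to the Lewis-acid debenzylation.

Step 3
Reactants: 3 3-(benzyloxy)-5-bromo-4-methoxybenzaldehyde
Product: 4 3-allyl-5-(benzyloxy)-4-methoxybenzaldehyde
Conditions: allylSnBu3, Pd(PPh3)4 (5 mol %), toluene, 105 °C
Reagents that add atoms: allyltributylstannane, C=CC[Sn](CCCC)(CCCC)CCCC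
Why: Stille coupling (oxidative addition of the aryl bromide to zerovalent palladium, allyl transfer from tin, reductive elimination) places a robust allyl group at the future C5', the aldehyde being inert to the stannane without a Lewis acid.

Step 4
Reactants: 4 3-allyl-5-(benzyloxy)-4-methoxybenzaldehyde
Product: 5 1-allyl-3-(benzyloxy)-2-methoxy-5-(2-methoxyvinyl)benzene (E/Z mixture)
Conditions: Ph3P(CH2OMe)Cl, KOtBu, THF, 0 °C → rt
Reagents that add atoms: (methoxymethyl)triphenylphosphonium chloride, COC[P+](c1ccccc1)(c1ccccc1)c1ccccc1.[Cl-]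
Why: Wittig reaction with the methoxymethylene ylide homologates the aldehyde to an enol ether, a masked arylacetaldehyde whose alkene geometry is irrelevant.

Step 5
Reactants: 5 1-allyl-3-(benzyloxy)-2-methoxy-5-(2-methoxyvinyl)benzene
Product: 7 2-(3-allyl-5-(benzyloxy)-4-methoxyphenyl)acetic acid, via arylacetaldehyde 6 (not isolated)
Conditions: 2 M aq. HCl, THF, 50 °C; then crude 6, NaClO2, NaH2PO4, 2-methyl-2-butene, t-BuOH/H2O, 0 °C → rt
Reagents that add atoms: water, O; sodium chlorite, [Na+].[O-]Cl=O
Why: Acid hydrolysis of the enol ether gives the arylacetaldehyde, which a Pinnick oxidation converts to the acid while 2-methyl-2-butene scavenges hypochlorous acid and so protects the allyl group.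

Step 6
Reactants: 7 2-(3-allyl-5-(benzyloxy)-4-methoxyphenyl)acetic acid; 8 (R)-4-benzyloxazolidin-2-one
Product: 10 (R)-3-[2-(3-allyl-5-(benzyloxy)-4-methoxyphenyl)acetyl]-4-benzyloxazolidin-2-one, via pivalic mixed anhydride 9 (not isolated)
Conditions: t-BuCOCl, Et3N, THF, −20 °C; then 8, LiCl, −20 °C → rt
Reagents that add atoms: none
Why: N-acylation of the oxazolidinone through the mixed pivalic anhydride, which is attacked at its less hindered arylacetyl carbonyl, attaches the chiral auxiliary.

Step 7
Reactants: 10 (R)-3-[2-(3-allyl-5-(benzyloxy)-4-methoxyphenyl)acetyl]-4-benzyloxazolidin-2-one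
Product: 12 (R)-3-[(S)-2-(3-allyl-5-(benzyloxy)-4-methoxyphenyl)-3-hydroxypropanoyl]-4-benzyloxazolidin-2-one, via titanium enolate 11 (not isolated)
Conditions: TiCl4 (1.05 equiv), i-Pr2NEt (1.1 equiv), CH2Cl2, 0 °C; then 1,3,5-trioxane (1.2 equiv), TiCl4 (1.05 equiv), 0 °C; aq. NH4Cl
Reagents that add atoms: 1,3,5-trioxane, C1OCOCO1
Why: Soft enolization with TiCl4 and amine gives the chelated (Z)-enolate, whose face syn to the C4 benzyl group of the (R)-auxiliary is blocked, so the TiCl4-opened trioxane (an oxocarbenium ion) should add to the open face and set C3 as S (auxiliary-controlled hydroxymethylation of a titanium enolate).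

Step 8
Reactants: 12 (R)-3-[(S)-2-(3-allyl-5-(benzyloxy)-4-methoxyphenyl)-3-hydroxypropanoyl]-4-benzyloxazolidin-2-one
Product: 14 (S)-2-(3-allyl-5-(benzyloxy)-4-methoxyphenyl)-3-hydroxypropanoic acid, via peroxy acid 13 (not isolated)
Conditions: LiOH, 30% H2O2, THF/H2O, 0 °C; then aq. Na2SO3; 1 M HCl to pH 2
Reagents that add atoms: hydrogen peroxide, OO
Why: The hydroperoxide anion attacks the exocyclic imide carbonyl selectively and is too weakly basic to epimerize the α-aryl centre, sulfite then reduces the peroxy acid, and the auxiliary is recovered (standard hydroperoxide cleavage of an N-acyloxazolidinone).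

Step 9
Reactants: 14 (S)-2-(3-allyl-5-(benzyloxy)-4-methoxyphenyl)-3-hydroxypropanoic acid
Product: 15 (S)-3-(3-allyl-5-(benzyloxy)-4-methoxyphenyl)oxetan-2-one
Conditions: PPh3, DIAD, THF, −78 °C → rt
Reagents that add atoms: none
Why: Intramolecular Mitsunobu reaction with hydroxyl-group activation, in which the carboxylate displaces the primary oxyphosphonium group (4-exo-tet) so that C3 is not touched and keeps its configuration.

Step 10
Reactants: 15 (S)-3-(3-allyl-5-(benzyloxy)-4-methoxyphenyl)oxetan-2-one; 16 3,5-bis(benzyloxy)phenol
Product: 19 (S)-3-(3-allyl-5-(benzyloxy)-4-methoxyphenyl)-5,7-bis(benzyloxy)chroman-4-one, via aryloxy acid 17 (not isolated), via acyl trifluoroacetate 18 (not isolated)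
Conditions: 16 (1.5 equiv), NaH, MeCN, 0 °C; slow addition of 15, 0 °C → rt; then CF3CO2H, (CF3CO)2O, CH2Cl2, 0 °C → rt; pH 7 work-up
Reagents that add atoms: none
Why: The sodium phenoxide of 16 attacks the CH2 carbon of the strained lactone in an SN2 alkyl–oxygen cleavage (O1–C2 bond) and frees C4 as a carboxylate; after acidification the acyl trifluoroacetate 18 acylates the ring A carbon ortho to the new ether oxygen, which is activated by three ether oxygens (C4–C4a bond), and the lactone oxygen leaves as trifluoroacetic acid. The closest known reaction types are the β-carbon ring opening of β-propiolactones by phenoxides and the trifluoroacetic-anhydride-mediated intramolecular Friedel–Crafts acylation of 3-aryloxypropanoic acids to chroman-4-ones, here joined in one flask. Ring C closes in the acylation as a 6-exo-trig attack of C4a on the acyl carbon, the four-membered ring being opened and not closed. No new stereocentre is formed: C3 should keep the S configuration set in step 7 because neither bond is made at C3, the carboxylate stage offers no elimination path, and the acylation stage contains no base. The step needs O- rather than C-alkylation of the ambident phenoxide and alkyl–oxygen rather than acyl–oxygen cleavage, which the phenoxide in a polar aprotic solvent, the strain-driven irreversible displacement and the shielding of the carbonyl by the α-aryl group should secure, while slow addition of 15 to excess phenoxide should suppress oligomerization through the new carboxylate. Regiochemistry of the acylation is no issue because ring A is symmetric: both carbons ortho to O1 are equivalent and the carbon between the two benzyloxy groups cannot be reached by the tether.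

Step 11
Reactants: 19 (S)-3-(3-allyl-5-(benzyloxy)-4-methoxyphenyl)-5,7-bis(benzyloxy)chroman-4-one
Product: 20 (S)-3-(3-allyl-5-hydroxy-4-methoxyphenyl)-5,7-dihydroxychroman-4-one
Conditions: BCl3, C6HMe5, CH2Cl2, −78 °C; MeOH quench, aqueous work-up
Reagents that add atoms: none
Why: BCl3 cleaves the three aryl benzyl ethers at −78 °C while pentamethylbenzene traps the benzyl cations by Friedel–Crafts alkylation, so neither the electron-rich rings nor the allyl group should be benzylated, the unchelated methyl ether should survive, and without base C3 should not epimerize.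

Step 12
Reactants: 20 (S)-3-(3-allyl-5-hydroxy-4-methoxyphenyl)-5,7-dihydroxychroman-4-one
Product: 21 (3S)-5,7,3'-trihydroxy-4'-methoxy-5'-prenylisoflavanone
Conditions: second-generation Grubbs catalyst (H2IMes)(PCy3)Cl2Ru=CHPh (5 mol %), 2-methyl-2-butene (excess), CH2Cl2, 40 °C
Reagents that add atoms: 2-methyl-2-butene, CC=C(C)C
Why: Olefin cross-metathesis of the terminal allyl group with excess 2-methyl-2-butene exchanges the methylidene end for an isopropylidene end under neutral conditions that tolerate free phenols and leave C3 alone, so the acid-sensitive prenyl group appears only in the last step.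

**Compound list**
1 | 3-bromo-4,5-dihydroxybenzaldehyde | O=Cc1cc(O)c(O)c(Br)c1 | starting material
2 | 3-bromo-5-hydroxy-4-methoxybenzaldehyde | COc1c(O)cc(C=O)cc1Br | intermediate
3 | 3-(benzyloxy)-5-bromo-4-methoxybenzaldehyde | COc1c(OCc2ccccc2)cc(C=O)cc1Br | intermediate
4 | 3-allyl-5-(benzyloxy)-4-methoxybenzaldehyde | COc1c(OCc2ccccc2)cc(C=O)cc1CC=C | intermediate
5 | 1-allyl-3-(benzyloxy)-2-methoxy-5-(2-methoxyvinyl)benzene (E/Z mixture) | COC=Cc1cc(CC=C)c(OC)c(OCc2ccccc2)c1 | intermediate
6 | 2-(3-allyl-5-(benzyloxy)-4-methoxyphenyl)acetaldehyde (not isolated) | COc1c(OCc2ccccc2)cc(CC=O)cc1CC=C | intermediate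
7 | 2-(3-allyl-5-(benzyloxy)-4-methoxyphenyl)acetic acid | COc1c(OCc2ccccc2)cc(CC(=O)O)cc1CC=C | intermediate
8 | (R)-4-benzyloxazolidin-2-one | O=C1N[C@H](Cc2ccccc2)CO1 | starting material
9 | mixed anhydride of 7 with pivalic acid (not isolated) | COc1c(OCc2ccccc2)cc(CC(=O)OC(=O)C(C)(C)C)cc1CC=C | intermediate
10 | (R)-3-[2-(3-allyl-5-(benzyloxy)-4-methoxyphenyl)acetyl]-4-benzyloxazolidin-2-one | COc1c(OCc2ccccc2)cc(CC(=O)N2[C@H](Cc3ccccc3)COC2=O)cc1CC=C | intermediate
11 | trichlorotitanium (Z)-enolate of 10 (not isolated) | COc1c(OCc2ccccc2)cc(/C=C(\O[Ti](Cl)(Cl)Cl)N2[C@H](Cc3ccccc3)COC2=O)cc1CC=C | intermediate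
12 | (R)-3-[(S)-2-(3-allyl-5-(benzyloxy)-4-methoxyphenyl)-3-hydroxypropanoyl]-4-benzyloxazolidin-2-one | COc1c(OCc2ccccc2)cc([C@H](C(=O)N2[C@H](Cc3ccccc3)COC2=O)CO)cc1CC=C | intermediate
13 | (S)-2-(3-allyl-5-(benzyloxy)-4-methoxyphenyl)-3-hydroxypropaneperoxoic acid, present as its lithium salt (not isolated) | COc1c(OCc2ccccc2)cc([C@H](C(=O)OO)CO)cc1CC=C | intermediate
14 | (S)-2-(3-allyl-5-(benzyloxy)-4-methoxyphenyl)-3-hydroxypropanoic acid | COc1c(OCc2ccccc2)cc([C@H](C(=O)O)CO)cc1CC=C | intermediate
15 | (S)-3-(3-allyl-5-(benzyloxy)-4-methoxyphenyl)oxetan-2-one | COc1c(OCc2ccccc2)cc([C@H]2COC2=O)cc1CC=C | intermediate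
16 | 3,5-bis(benzyloxy)phenol | Oc1cc(OCc2ccccc2)cc(OCc2ccccc2)c1 | starting material
17 | (S)-2-(3-allyl-5-(benzyloxy)-4-methoxyphenyl)-3-[3,5-bis(benzyloxy)phenoxy]propanoic acid, formed as its sodium salt (not isolated) | COc1c(OCc2ccccc2)cc([C@H](C(=O)O)COc2cc(OCc3ccccc3)cc(OCc3ccccc3)c2)cc1CC=C | intermediate
18 | mixed anhydride of 17 with trifluoroacetic acid (not isolated) | COc1c(OCc2ccccc2)cc([C@H](C(=O)OC(=O)C(F)(F)F)COc2cc(OCc3ccccc3)cc(OCc3ccccc3)c2)cc1CC=C | intermediate
19 | (S)-3-(3-allyl-5-(benzyloxy)-4-methoxyphenyl)-5,7-bis(benzyloxy)chroman-4-one | COc1c(OCc2ccccc2)cc([C@H]2COc3cc(OCc4ccccc4)cc(OCc4ccccc4)c3C2=O)cc1CC=C | intermediate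
20 | (S)-3-(3-allyl-5-hydroxy-4-methoxyphenyl)-5,7-dihydroxychroman-4-one | COc1c(O)cc([C@H]2COc3cc(O)cc(O)c3C2=O)cc1CC=C | intermediate
21 | (3S)-5,7,3'-trihydroxy-4'-methoxy-5'-prenylisoflavanone, that is (S)-5,7-dihydroxy-3-[3-hydroxy-4-methoxy-5-(3-methylbut-2-en-1-yl)phenyl]chroman-4-one | COc1c(O)cc([C@H]2COc3cc(O)cc(O)c3C2=O)cc1CC=C(C)C | target

**Step count and risks**
Total steps: 12. Longest linear sequence: 12 steps (1 to 21); 8 and 16 enter as purchased compounds in steps 6 and 10.

The three steps most likely to fail:

First, step 10. The ambident phenoxide may alkylate at carbon, or attack the lactone carbonyl instead of the CH2 group. The lactone may oligomerize through the carboxylate it releases. The phenoxide may also enolize the lactone and erode the configuration at C3, and trifluoroacetic anhydride may acylate the activated ring A. The fallback sets out from 12 and forms the two bonds in separate known steps without the lactone. Mitsunobu etherification of 12 with 16 (PPh3, DIAD, toluene, 0 °C) should give the aryl ether imide (R)-3-[(S)-2-(3-allyl-5-(benzyloxy)-4-methoxyphenyl)-3-(3,5-bis(benzyloxy)phenoxy)propanoyl]-4-benzyloxazolidin-2-one F1. Cleavage with LiOH/H2O2 at 0 °C should then release the auxiliary and give acid 17, now isolated. Cyclization of 17 with trifluoroacetic anhydride in CH2Cl2 comes back to the route at 19.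

Second, step 9. The activated hydroxy acid may fragment by decarboxylative anti-elimination to a styrene instead of closing the four-membered ring. The fallback sets out from 14 and activates the carboxyl group instead of the hydroxyl group (PhSO2Cl, pyridine, 0 °C). The ring then closes by O-acylation, and the hydroxyl group never becomes a leaving group, so the fragmentation path is absent; the cost is a risk of enolization of the activated acid, which the low temperature should limit. It comes back at 15, and no further compound arises (F0).

Third, step 7. TiCl4 may cleave the benzyl ether through chelation by the two neighbouring ether oxygens, the activated formaldehyde may attack the allyl group in a Prins-type reaction, or the adduct may revert by retro-aldol loss of formaldehyde. The fallback sets out from 10 and replaces the Lewis-acid hydroxymethylation by an enolate alkylation. The sodium enolate (NaN(SiMe3)2, THF, −78 °C) is alkylated with 4-methoxybenzyl chloromethyl ether on the same open face, which should give (R)-3-[(S)-2-(3-allyl-5-(benzyloxy)-4-methoxyphenyl)-3-((4-methoxybenzyl)oxy)propanoyl]-4-benzyloxazolidin-2-one F2. Oxidative removal of the 4-methoxybenzyl group with DDQ (CH2Cl2/pH 7 buffer, 0 °C) comes back to the route at 12.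

**Further compounds**
F1 | step 10 | (R)-3-[(S)-2-(3-allyl-5-(benzyloxy)-4-methoxyphenyl)-3-(3,5-bis(benzyloxy)phenoxy)propanoyl]-4-benzyloxazolidin-2-one | COc1c(OCc2ccccc2)cc([C@H](C(=O)N2[C@H](Cc3ccccc3)COC2=O)COc2cc(OCc3ccccc3)cc(OCc3ccccc3)c2)cc1CC=C
F0 | step 9 | none | none
F2 | step 7 | (R)-3-[(S)-2-(3-allyl-5-(benzyloxy)-4-methoxyphenyl)-3-((4-methoxybenzyl)oxy)propanoyl]-4-benzyloxazolidin-2-one | COc1c(OCc2ccccc2)cc([C@H](C(=O)N2[C@H](Cc3ccccc3)COC2=O)COCc2ccc(OC)cc2)cc1CC=C
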